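**Retrosynthetic overview**
1. Arecatannin B1 ⇐ hydrogenolysis of its 13-fold O-benzylated trimer carrying bromine caps at C8 of the upper and the lower unit.
2. The two epicatechin units (2,3-cis-3,4-trans) ⇐ face-selective epoxidation and anti hydride opening of a bis(4-aryl-flav-2-ene), the C4 aryl groups relaying configuration to C3 and C2; the bis-flavene ⇐ reduction and syn-dehydration of a trimer bis(flavan-3-one).
3. Key disconnection (both interflavan bonds): reversed-polarity α-arylation of a flavan-3-one. An α-keto C4 cation (enolonium ion, from a 4-alkoxyflavan-3-one) is attacked by ring A of the flavan below: C6 of the 8-bromo-capped catechin unit first (4→6), then C8 of the resulting dimer on the 8-bromo-capped enolonium of the upper unit (4→8).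
4. All three units ⇐ (+)-catechin (benzylation; DDQ oxygenation at C4 and Dess–Martin oxidation for the enolonium precursor; NBS capping of the lower unit and of the upper-unit electrophile).
5. Ring order: no ring is built. The three chroman cores come intact from catechin and are joined from the lower unit upward; only C2/C3 of the upper two heterocycles are re-set at the end.

Assumption: (+)-catechin (2R,3S) is the only chiral starting material; all reagents named in the conditions are commercial.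

**Step 1**
Reactants: 1 (+)-catechin
Product: 2 5,7,3',4'-tetra-O-benzyl-(+)-catechin
Conditions: BnBr, K2CO3, DMF, 0 °C to rt
Reagents that add atoms: benzyl bromide BrCc1ccccc1
Why: Williamson etherification in which K2CO3 ionizes only the four phenols, so the secondary 3-OH stays free and no stereocenter is touched.

**Step 2**
Reactants: 2 5,7,3',4'-tetra-O-benzyl-(+)-catechin
Product: 3 (2R,3S,4S)-4-(2-ethoxyethoxy)-5,7,3',4'-tetra-O-benzylflavan-3-ol
Conditions: DDQ, HOCH2CH2OEt, CH2Cl2, rt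
Reagents that add atoms: 2-ethoxyethanol CCOCCO
Why: DDQ benzylic oxidation (hydride abstraction from C4 gives the cation stabilized by ring A, which the alcohol captures trans to the 2-aryl group), the known oxidative C4 functionalization of benzylated flavan-3-ols.

**Step 3**
Reactants: 3 (2R,3S,4S)-4-(2-ethoxyethoxy)-5,7,3',4'-tetra-O-benzylflavan-3-ol
Product: 4 (2R,4S)-4-(2-ethoxyethoxy)-5,7,3',4'-tetra-O-benzylflavan-3-one
Conditions: Dess–Martin periodinane, wet CH2Cl2, rt
Reagents that add atoms: none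
Why: Dess–Martin oxidation of the secondary carbinol under near-neutral conditions (as used for tetra-O-benzylcatechin itself) gives the α-alkoxy ketone, a storable enolonium equivalent, without epimerizing C2.

**Step 4**
Reactants: 4 (2R,4S)-4-(2-ethoxyethoxy)-5,7,3',4'-tetra-O-benzylflavan-3-one
Product: 5 (2R,4S)-8-bromo-4-(2-ethoxyethoxy)-5,7,3',4'-tetra-O-benzylflavan-3-one
Conditions: NBS (1.0 equiv), CH2Cl2, −78 to −20 °C, dark
Reagents that add atoms: N-bromosuccinimide O=C1CCC(=O)N1Br
Why: electrophilic aromatic bromination of the phloroglucinol-type ring A at C8 (C6 lies between two benzyloxy groups) is far faster at low temperature than bromination of the non-enolized ketone, so C2 and C4 are untouched; the cap keeps the upper unit from acting as a C8 nucleophile in step 8.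

**Step 5**
Reactants: 2 5,7,3',4'-tetra-O-benzyl-(+)-catechin
Product: 6 8-bromo-5,7,3',4'-tetra-O-benzyl-(+)-catechin
Conditions: NBS, CH2Cl2, −78 °C to rt
Reagents that add atoms: N-bromosuccinimide O=C1CCC(=O)N1Br
Why: electrophilic aromatic bromination goes to C8 of ring A (C6 lies between two benzyloxy groups), a known selectivity; the bromine caps C8 so that only C6 can later act as the nucleophile.

**Step 6**
Reactants: 6 8-bromo-5,7,3',4'-tetra-O-benzyl-(+)-catechin
Product: 7 8-bromo-3,5,7,3',4'-penta-O-benzyl-(+)-catechin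
Conditions: NaH, BnBr, DMF, 0 °C to rt
Reagents that add atoms: benzyl bromide BrCc1ccccc1
Why: Williamson etherification of the 3-OH, so that the lower unit cannot be dehydrated in step 10; the aryl bromide and both stereocenters are inert.

**Step 7**
Reactants: 4 (2R,4S)-4-(2-ethoxyethoxy)-5,7,3',4'-tetra-O-benzylflavan-3-one; 7 8-bromo-3,5,7,3',4'-penta-O-benzyl-(+)-catechin (3 equiv)
Product: 9 (2R)-tetra-O-benzyl-3-oxoflavan-(4β→6)-8-bromo-penta-O-benzylcatechin (dimer ketone; C4 aryl trans to the 2-aryl group), via enolonium triflate 8 (not isolated)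
Conditions: TMSOTf (0.3 equiv), CH2Cl2, 4 Å molecular sieves, −78 to −30 °C; 4 added slowly to 7
Reagents that add atoms: none
Why: Proposed new method: TMSOTf ionizes the C4–O bond of 4 to the α-keto benzylic cation 8, an enolonium ion in which the normally nucleophilic α-carbon of the ketone is electrophilic (still stabilized by O1 and the 5,7-dialkoxy ring A), and the only free ring-A carbon of 7 (C6; C8 is bromine-capped) attacks it in a Friedel–Crafts α-arylation of the ketone, entering pseudo-axially on the face opposite the 2-aryl group (2,4-trans, as in arylations of 2-arylchroman-4-yl cations) so that C2 dictates the new C4 center; slow addition of 4 to the excess nucleophile keeps self-condensation of 4 down, and capture at low temperature must outrun loss of H-2, because 8 is the keto tautomer of a 3-hydroxyflavylium ion; closest known types are the TMSOTf coupling of 4-alkoxyflavan-3-ols with flavan nucleophiles and Lewis-acid α-arylation of ketones through α-keto carbocations.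

**Step 8**
Reactants: 5 (2R,4S)-8-bromo-4-(2-ethoxyethoxy)-5,7,3',4'-tetra-O-benzylflavan-3-one; 9 dimer ketone (1.5 equiv)
Product: 11 (2R)-8-bromo-tetra-O-benzyl-3-oxoflavan-(4β→8)-(2R)-tetra-O-benzyl-3-oxoflavan-(4β→6)-8-bromo-penta-O-benzylcatechin (trimer diketone; both C4 aryl groups trans to the 2-aryl groups), via 8-bromo enolonium triflate 10 (not isolated)
Conditions: TMSOTf (0.3 equiv), CH2Cl2, 4 Å molecular sieves, −78 to −30 °C; 5 added slowly to 9
Reagents that add atoms: none
Why: Proposed new method: the same enolonium α-arylation through the 8-bromo ion 10, now on the dimer, whose only free ring-A positions are in the ketone unit and whose C8 is the more accessible one (4→8, as in classical chain extension); the bromine cap leaves the electrophile and the upper unit of the product only a hindered, deactivated C6, so self-condensation and growth beyond the trimer are slow next to attack by the free C8 of 9; the existing α-keto C4–H is pseudo-equatorial and poorly aligned for enolization, so the first interflavan center survives, and the new C4 is again set trans to the 2-aryl group; closest known types as in step 7.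

**Step 9**
Reactants: 11 trimer diketone
Product: 12 8-bromo-tetra-O-benzylcatechin-(4β→8)-tetra-O-benzylcatechin-(4β→6)-8-bromo-penta-O-benzylcatechin (trimer diol; both new carbinols 3S with OH cis to the C4 aryl and trans to the 2-aryl)
Conditions: NaBH4, THF/MeOH, −20 °C
Reagents that add atoms: none
Why: substrate-controlled hydride reduction: in each 2,4-trans ketone the bulky C4 aryl is pseudo-axial (peri strain with 5-OBn) and shields its face more than the pseudo-equatorial 2-aryl shields the other, so hydride enters anti to the C4 aryl and each carbinol is formed cis to it and cis to H-2 (2,3-trans-3,4-cis), which is not yet the natural configuration but is exactly the geometry the next step needs.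

**Step 10**
Reactants: 12 trimer diol
Product: 14 bis(flav-2-ene) trimer (upper and middle units are 5,7,3',4'-tetra-O-benzyl-2-aryl-4H-chromenes with C2=C3; C4 centers as in 11), via bis-sulfamate salt 13 (not isolated)
Conditions: Burgess reagent (MeO2C–N–SO2–NEt3 inner salt), toluene, rt then 70 °C
Reagents that add atoms: none
Why: Burgess dehydration by syn-elimination through the sulfamate ester: the only β-hydrogen cis to each C3–O is H-2 (H-4 is trans), so both units give the 2-aryl-4H-chromene enol ethers; C2 and C3 become sp2 while the C4 centers, which now carry the stereochemical information, are untouched.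

**Step 11**
Reactants: 14 bis(flav-2-ene) trimer
Product: 16 8-bromo-tetra-O-benzylepicatechin-(4β→8)-tetra-O-benzylepicatechin-(4β→6)-8-bromo-penta-O-benzylcatechin, via bis-epoxide 15 (not isolated)
Conditions: DMDO (acetone), CH2Cl2, −78 to −20 °C; then LiBHEt3, THF, −78 to 0 °C
Reagents that add atoms: dimethyldioxirane CC1(C)OO1
Why: glycal-type epoxidation followed by anti hydride opening: DMDO adds to each electron-rich enol ether from the face opposite the pseudo-axial C4 aryl (C3–O trans to the interflavan bond), and LiBHEt3 opens the epoxy ether at the benzylic acetal carbon C2 with inversion (hydride anti to the leaving oxygen, as for 1-aryl-1,2-anhydro sugars), leaving the 2-aryl cis to the 3-OH, i.e. (2R,3R) 2,3-cis-3,4-trans epicatechin units.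

**Step 12**
Reactants: 16 protected trimer
Product: 17 arecatannin B1
Conditions: H2 (1 atm), Pd(OH)2/C, Et3N, THF/MeOH/H2O, rt
Reagents that add atoms: none
Why: hydrogenolysis of the 13 benzyl ethers with simultaneous hydrodebromination of both C8 caps; the cyclic benzylic C2–O1 ethers and the interflavan bonds survive these acid-free conditions and no stereocenter is affected.

**Compound list**
1 | (+)-catechin, (2R,3S)-2-(3,4-dihydroxyphenyl)chroman-3,5,7-triol | Oc1cc(O)c2c(c1)O[C@H](c1ccc(O)c(O)c1)[C@@H](O)C2 | starting material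
2 | 5,7,3',4'-tetra-O-benzyl-(+)-catechin (2R,3S) | c3ccccc3COc1cc(OCc3ccccc3)c2c(c1)O[C@H](c1ccc(OCc3ccccc3)c(OCc3ccccc3)c1)[C@@H](O)C2 | intermediate
3 | (2R,3S,4S)-4-(2-ethoxyethoxy)-5,7,3',4'-tetra-O-benzylflavan-3-ol (alkoxy group trans to the 2-aryl group) | c3ccccc3COc1cc(OCc3ccccc3)c2c(c1)O[C@H](c1ccc(OCc3ccccc3)c(OCc3ccccc3)c1)[C@@H](O)[C@H]2OCCOCC | intermediate
4 | (2R,4S)-4-(2-ethoxyethoxy)-5,7,3',4'-tetra-O-benzylflavan-3-one | c3ccccc3COc1cc(OCc3ccccc3)c2c(c1)O[C@H](c1ccc(OCc3ccccc3)c(OCc3ccccc3)c1)C(=O)[C@H]2OCCOCC | intermediate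
5 | (2R,4S)-8-bromo-4-(2-ethoxyethoxy)-5,7,3',4'-tetra-O-benzylflavan-3-one | c3ccccc3COc1cc(OCc3ccccc3)c2c(c1Br)O[C@H](c1ccc(OCc3ccccc3)c(OCc3ccccc3)c1)C(=O)[C@H]2OCCOCC | intermediate
6 | (2R,3S)-8-bromo-5,7,3',4'-tetra-O-benzylcatechin | c3ccccc3COc1cc(OCc3ccccc3)c2c(c1Br)O[C@H](c1ccc(OCc3ccccc3)c(OCc3ccccc3)c1)[C@@H](O)C2 | intermediate
7 | (2R,3S)-8-bromo-3,5,7,3',4'-penta-O-benzylcatechin | c3ccccc3COc1cc(OCc3ccccc3)c2c(c1Br)O[C@H](c1ccc(OCc3ccccc3)c(OCc3ccccc3)c1)[C@@H](OCc3ccccc3)C2 | intermediate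
8 | (2R)-5,7,3',4'-tetra-O-benzyl-3-oxoflavan-4-ylium triflate (enolonium ion, cation at C4) | c3ccccc3COc1cc(OCc3ccccc3)c2c(c1)O[C@H](c1ccc(OCc3ccccc3)c(OCc3ccccc3)c1)C(=O)[CH+]2.[O-]S(=O)(=O)C(F)(F)F | intermediate (not isolated)
9 | dimer ketone: (2R)-tetra-O-benzyl-3-oxoflavan joined C4→C6 to 8-bromo-penta-O-benzylcatechin, C4 aryl trans to the 2-aryl (4β) | c3ccccc3COc1cc(OCc3ccccc3)c2c(c1)O[C@H](c1ccc(OCc3ccccc3)c(OCc3ccccc3)c1)C(=O)[C@H]2c1c(OCc3ccccc3)c(Br)c2c(c1OCc3ccccc3)C[C@H](OCc3ccccc3)[C@@H](c1ccc(OCc3ccccc3)c(OCc3ccccc3)c1)O2 | intermediate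
10 | (2R)-8-bromo-5,7,3',4'-tetra-O-benzyl-3-oxoflavan-4-ylium triflate (8-bromo enolonium ion, cation at C4) | c3ccccc3COc1cc(OCc3ccccc3)c2c(c1Br)O[C@H](c1ccc(OCc3ccccc3)c(OCc3ccccc3)c1)C(=O)[CH+]2.[O-]S(=O)(=O)C(F)(F)F | intermediate (not isolated)
11 | trimer diketone: (2R)-8-bromo-tetra-O-benzyl-3-oxoflavan joined C4→C8 to the ketone unit of 9, both ketone units 2,4-trans | c3ccccc3COc1cc(OCc3ccccc3)c2c(c1Br)O[C@H](c1ccc(OCc3ccccc3)c(OCc3ccccc3)c1)C(=O)[C@H]2c1c(OCc3ccccc3)cc(OCc3ccccc3)c2c1O[C@H](c1ccc(OCc3ccccc3)c(OCc3ccccc3)c1)C(=O)[C@H]2c1c(OCc3ccccc3)c(Br)c2c(c1OCc3ccccc3)C[C@H](OCc3ccccc3)[C@@H](c1ccc(OCc3ccccc3)c(OCc3ccccc3)c1)O2 | intermediate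
12 | trimer diol: both ketones of 11 reduced to (3S) carbinols, OH cis to the C4 aryl and trans to the 2-aryl (2,3-trans-3,4-cis) | c3ccccc3COc1cc(OCc3ccccc3)c2c(c1Br)O[C@H](c1ccc(OCc3ccccc3)c(OCc3ccccc3)c1)[C@@H](O)[C@H]2c1c(OCc3ccccc3)cc(OCc3ccccc3)c2c1O[C@H](c1ccc(OCc3ccccc3)c(OCc3ccccc3)c1)[C@@H](O)[C@H]2c1c(OCc3ccccc3)c(Br)c2c(c1OCc3ccccc3)C[C@H](OCc3ccccc3)[C@@H](c1ccc(OCc3ccccc3)c(OCc3ccccc3)c1)O2 | intermediate
13 | bis(triethylammonium) salt of the 3-O-[N-(methoxycarbonyl)sulfamate] diester of 12 | c3ccccc3COc1cc(OCc3ccccc3)c2c(c1Br)O[C@H](c1ccc(OCc3ccccc3)c(OCc3ccccc3)c1)[C@@H](OS(=O)(=O)[N-]C(=O)OC)[C@H]2c1c(OCc3ccccc3)cc(OCc3ccccc3)c2c1O[C@H](c1ccc(OCc3ccccc3)c(OCc3ccccc3)c1)[C@@H](OS(=O)(=O)[N-]C(=O)OC)[C@H]2c1c(OCc3ccccc3)c(Br)c2c(c1OCc3ccccc3)C[C@H](OCc3ccccc3)[C@@H](c1ccc(OCc3ccccc3)c(OCc3ccccc3)c1)O2.CC[NH+](CC)CC.CC[NH+](CC)CC | intermediate (not isolated)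
14 | bis(flav-2-ene) trimer: upper and middle units are 2-aryl-4H-chromenes (C2=C3), C4 centers as in 11 | c3ccccc3COc1cc(OCc3ccccc3)c2c(c1Br)OC(c1ccc(OCc3ccccc3)c(OCc3ccccc3)c1)=C[C@H]2c1c(OCc3ccccc3)cc(OCc3ccccc3)c2c1OC(c1ccc(OCc3ccccc3)c(OCc3ccccc3)c1)=C[C@H]2c1c(OCc3ccccc3)c(Br)c2c(c1OCc3ccccc3)C[C@H](OCc3ccccc3)[C@@H](c1ccc(OCc3ccccc3)c(OCc3ccccc3)c1)O2 | intermediate
15 | bis(2,3-epoxide) of 14, both epoxide oxygens trans to the C4 aryl groups | c3ccccc3COc1cc(OCc3ccccc3)c2c(c1Br)O[C@@]4(c1ccc(OCc3ccccc3)c(OCc3ccccc3)c1)[C@H](O4)[C@H]2c1c(OCc3ccccc3)cc(OCc3ccccc3)c2c1O[C@@]4(c1ccc(OCc3ccccc3)c(OCc3ccccc3)c1)[C@H](O4)[C@H]2c1c(OCc3ccccc3)c(Br)c2c(c1OCc3ccccc3)C[C@H](OCc3ccccc3)[C@@H](c1ccc(OCc3ccccc3)c(OCc3ccccc3)c1)O2 | intermediate (not isolated)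
16 | 8-bromo-tetra-O-benzylepicatechin-(4β→8)-tetra-O-benzylepicatechin-(4β→6)-8-bromo-penta-O-benzylcatechin | c3ccccc3COc1cc(OCc3ccccc3)c2c(c1Br)O[C@H](c1ccc(OCc3ccccc3)c(OCc3ccccc3)c1)[C@H](O)[C@H]2c1c(OCc3ccccc3)cc(OCc3ccccc3)c2c1O[C@H](c1ccc(OCc3ccccc3)c(OCc3ccccc3)c1)[C@H](O)[C@H]2c1c(OCc3ccccc3)c(Br)c2c(c1OCc3ccccc3)C[C@H](OCc3ccccc3)[C@@H](c1ccc(OCc3ccccc3)c(OCc3ccccc3)c1)O2 | intermediate
17 | arecatannin B1, epicatechin-(4β→8)-epicatechin-(4β→6)-catechin | Oc1cc(O)c2c(c1)O[C@H](c1ccc(O)c(O)c1)[C@H](O)[C@H]2c1c(O)cc(O)c2c1O[C@H](c1ccc(O)c(O)c1)[C@H](O)[C@H]2c1c(O)cc2c(c1O)C[C@H](O)[C@@H](c1ccc(O)c(O)c1)O2 | target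

**Step count and risks**
Total steps: 12. Longest linear sequence: 9 steps (steps 1, 2, 3, 4, 8, 9, 10, 11, 12).

Step 7 (step 8 is the same reaction type, so the behaviour of the ion in step 7 tells how step 8 will go): the α-keto cation may form sluggishly next to the carbonyl, or may lose H-2 to the achiral 3-hydroxyflavylium tautomer before it is captured, which would erase the control of C4 by C2. The fallback generates the enolonium oxidatively from an enol silane instead of by ionizing a C4–O bond. It sets out from 2: Dess–Martin oxidation gives tetra-O-benzylflavan-3-one F1; soft enolization (TMSOTf, Et3N, CH2Cl2, 0 °C) gives the C3–C4 trimethylsilyl enol ether F2; NBS at −78 °C brominates the enol silane (far more nucleophilic than the alkoxyarenes) to the 4-bromo ketone F3; AgOSO2CF3 then ionizes F3 at −78 °C in the presence of 7 to the same ion 8. The fallback returns to the route at 9.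

Step 10: the secondary sulfamate may ionize instead of eliminating (ring contraction through O1, or cleavage of an acid-labile interflavan bond). The fallback avoids the alcohol altogether and sets out from 11: kinetic deprotonation of the axial H-2 with KN(SiMe3)2 and trapping with PhNTf2 at −78 °C gives the bis(enol triflate) F4, and reduction with Pd(OAc)2, PPh3, HCO2H and Bu3N in DMF at 50 °C (the vinyl triflates react far faster than the hindered, electron-rich aryl bromides) returns to the route at 14.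

Step 11: the epoxy ether 15 may rearrange back to the 3-ketone, or the hydride may enter syn to the oxygen and give 2,3-trans units.

**Further compounds**
F1 | step 7 | (2R)-5,7,3',4'-tetra-O-benzylflavan-3-one | c3ccccc3COc1cc(OCc3ccccc3)c2c(c1)O[C@H](c1ccc(OCc3ccccc3)c(OCc3ccccc3)c1)C(=O)C2
F2 | step 7 | (2R)-5,7,3',4'-tetra-O-benzyl-3-(trimethylsilyloxy)flav-3-ene (C3–C4 enol silane) | c3ccccc3COc1cc(OCc3ccccc3)c2c(c1)O[C@H](c1ccc(OCc3ccccc3)c(OCc3ccccc3)c1)C(O[Si](C)(C)C)=C2
F3 | step 7 | (2R,4S)-4-bromo-5,7,3',4'-tetra-O-benzylflavan-3-one (bromine trans to the 2-aryl group) | c3ccccc3COc1cc(OCc3ccccc3)c2c(c1)O[C@H](c1ccc(OCc3ccccc3)c(OCc3ccccc3)c1)C(=O)[C@H]2Br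
F4 | step 10 | bis(enol triflate) of 11 (C2=C3 with 3-OSO2CF3 in the upper and middle units, C4 centers as in 11) | c3ccccc3COc1cc(OCc3ccccc3)c2c(c1Br)OC(c1ccc(OCc3ccccc3)c(OCc3ccccc3)c1)=C(OS(=O)(=O)C(F)(F)F)[C@H]2c1c(OCc3ccccc3)cc(OCc3ccccc3)c2c1OC(c1ccc(OCc3ccccc3)c(OCc3ccccc3)c1)=C(OS(=O)(=O)C(F)(F)F)[C@H]2c1c(OCc3ccccc3)c(Br)c2c(c1OCc3ccccc3)C[C@H](OCc3ccccc3)[C@@H](c1ccc(OCc3ccccc3)c(OCc3ccccc3)c1)O2
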